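Everything rests on cutting the C11–C12 bond of ring C, the eight-membered ether C8–O–C15–C14–C13–C12–C11–C9 fused to ring B. The exploited feature: C12 is the unsubstituted end of the allyl triad C12–C13(CH3)–C14 hanging from the C8 oxygen, and C11 on C9 can bear a sulfonyl carbanion. A single zerovalent-palladium allylic alkylation closes ring C and leaves the Z C13=C14 olefin for epoxidation. Its precursor is a sclareolide-derived trans-decalin carrying 3β-OTBS, a C9–CH2SO2Ph arm and an 8α-OCH2CH(OBoc)C(CH3)=CH2 arm, both equatorial. The 3β-bromide comes last, from the C3 ketone via vinyl bromide and hydrogen-atom-transfer hydrogenation.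

Key step: step 10

Numbering and structure check: labdane numbering is used. C11 sits on C9, C12–C15 lie in ring C, C16 is the methyl on C13, C17 the methyl on C8, C18/C19 are on C4 and C20 is on C10. C5, C8, C9 and C10 of the target have the configuration of (+)-sclareolide. Bromine is 3β (equatorial, 3S). The epoxide is 13R,14S with C12 and C15 cis, so it derives from the Z olefin; its oxygen lies on the side of the C17/C20 methyls when ring C is drawn flat.

Design remark:
- An alkyl phenyl sulfone (pKa about 30) cannot be deprotonated by the alkoxide that an allylic carbonate releases.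
- Its preformed carbanion would be acylated by a methyl carbonate. The precursor therefore carries a tert-butyl carbonate and is deprotonated fully with LiN(i-Pr)2 before the catalyst is added.
- A second activating group on C11 is avoided. It would make C11 quaternary next to C9, between the axial C17 and C20 methyls.

Assumption: an engineered P450 BM3 hydroxylase of the kind known to oxidise sclareolide at C3 is at hand as cell lysate.

Step 1
Reactants: 1 (+)-sclareolide
Product: 2 3β-hydroxysclareolide
Conditions: engineered cytochrome P450 BM3 variant (E. coli lysate), NADP+ (cat.), phosphite dehydrogenase, Na2HPO3, air, KH2PO4/K2HPO4 buffer pH 8, 25 °C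
Reagents that add atoms: dioxygen, O=O
Why: Enzymatic C–H hydroxylation: engineered P450 BM3 variants are known to oxidise sclareolide at the C3 methylene remote from the electron-withdrawing lactone, and hydrogen abstraction–rebound with retention in the pocket replaces the equatorial 3β hydrogen, setting C3 as S.

Step 2
Reactants: 2 3β-hydroxysclareolide
Product: 3 3β-(tert-butyldimethylsilyloxy)sclareolide
Conditions: TBSOTf, 2,6-lutidine, CH2Cl2, 0 °C
Reagents that add atoms: tert-butyldimethylsilyl triflate, CC(C)(C)[Si](C)(C)OS(=O)(=O)C(F)(F)F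
Why: Standard silylation of a hindered equatorial secondary alcohol by the reactive silyl triflate; lutidine does not enolise the lactone and no stereocentre changes.

Step 3
Reactants: 3 3β-(tert-butyldimethylsilyloxy)sclareolide
Product: 4 3β-TBSO-sclareolide lactol (C12 anomers)
Conditions: i-Bu2AlH (1.1 equiv), CH2Cl2, −78 °C; aq. KNaC4H4O6
Reagents that add atoms: none
Why: Partial reduction of a γ-lactone by one equivalent of i-Bu2AlH at low temperature stops at the stable aluminium lactolate and should give the lactol as an inconsequential anomer mixture.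

Step 4
Reactants: 4 3β-TBSO-sclareolide lactol
Product: 5 3β-TBSO-11-iododrimane-8α-yl formate
Conditions: PhI(OAc)2, I2, CH2Cl2, visible light, 25 °C
Reagents that add atoms: iodine, [I][I]
Why: Suárez alkoxy-radical fragmentation: the lactol hypoiodite homolyses, β-scission of C11–C12 leaves C12 as the formate on O8 and iodine traps the primary C11 radical, a degradation known on the parent lactol that leaves C8 and C9 untouched.

Step 5
Reactants: 5 3β-TBSO-11-iododrimane-8α-yl formate; 6 thiophenol
Product: 8 3β-TBSO-11-(phenylthio)drimane-8α-ol, via sulfide formate 7 (not isolated)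
Conditions: PhSH, K2CO3, DMF, 50 °C; then MeOH, 25 °C
Reagents that add atoms: thiophenol (compound 6), Sc1ccccc1
Why: SN2 displacement of the primary iodide by the soft, weakly basic thiophenolate precedes base-catalysed transesterification of the formate, so no free alkoxide ever faces the γ-iodide and Grob fragmentation or oxetane closure is avoided.

Step 6
Reactants: 8 3β-TBSO-11-(phenylthio)drimane-8α-ol; 9 allyl bromide
Product: 11 8α-allyloxy-3β-TBSO-11-(phenylthio)drimane, via potassium alkoxide 10 (not isolated)
Conditions: KH, THF, 0 °C; then allyl bromide, n-Bu4NI (cat.), 0 → 25 °C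
Reagents that add atoms: allyl bromide (compound 9), C=CCBr
Why: Williamson etherification: the potassium alkoxide of the equatorial tertiary alcohol is alkylated by the unhindered allylic bromide, and this is done at the sulfide stage because a sulfone would compete as a carbon acid.

Step 7
Reactants: 11 8α-allyloxy-3β-TBSO-11-(phenylthio)drimane
Product: 12 8α-allyloxy-3β-TBSO-11-(phenylsulfonyl)drimane
Conditions: (NH4)6Mo7O24·4H2O (10 mol %), 30% H2O2, EtOH–THF, 0 → 25 °C
Reagents that add atoms: hydrogen peroxide, OO
Why: Molybdate-catalysed peroxide oxidation takes the sulfide through the sulfoxide to the sulfone much faster than it touches the electron-poor monosubstituted allyl ether olefin.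

Step 8
Reactants: 12 8α-allyloxy-3β-TBSO-11-(phenylsulfonyl)drimane
Product: 14 2-[3β-TBSO-11-(phenylsulfonyl)drimane-8α-yloxy]acetaldehyde, via secondary ozonide 13 (not isolated)
Conditions: O3, CH2Cl2, −78 °C; then Me2S, −78 → 25 °C
Reagents that add atoms: ozone, [O-][O+]=O
Why: Ozonolysis (Criegee mechanism) of the only olefin followed by reductive work-up gives the α-alkoxy aldehyde, while the sulfone, the silyl ether and the deactivated arene are inert to ozone.

Step 9
Reactants: 14 2-[3β-TBSO-11-(phenylsulfonyl)drimane-8α-yloxy]acetaldehyde; 15 isopropenylmagnesium bromide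
Product: 17 C11 phenyl sulfone bearing the C14 allylic tert-butyl carbonate (C14 epimers), via magnesium alkoxide 16 (not isolated)
Conditions: CH2=C(CH3)MgBr (1.3 equiv), THF, −78 °C; then Boc2O, −78 → 25 °C
Reagents that add atoms: isopropenylmagnesium bromide (compound 15), CC(=C)[Mg]Br; di-tert-butyl dicarbonate, CC(C)(C)OC(=O)OC(=O)OC(C)(C)C
Why: Grignard 1,2-addition to the unhindered aldehyde at −78 °C outruns deprotonation of the sulfone and Boc2O acylates the alkoxide in the same flask; C14 forms as both epimers, which is harmless because it becomes sp2 in step 10.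

Step 10
Reactants: 17 C11 phenyl sulfone bearing the C14 allylic tert-butyl carbonate
Product: 19 C11-(phenylsulfonyl) Z-oxocene (3β-TBSO; C11 epimers), via lithio sulfone 18 (not isolated)
Conditions: LiN(i-Pr)2 (1.1 equiv), THF (2 mM), −78 → −30 °C; then Pd(PPh3)4 (10 mol %), Ph2PCH2CH2PPh2 (10 mol %), −30 → 25 °C
Reagents that add atoms: none
Why: LiN(i-Pr)2 removes a C11 proton completely, the hindered tert-butyl carbonate resisting acylation by the carbanion, and zerovalent palladium then ionises either C14 epimer with inversion and loss of CO2 and tert-butoxide to one equilibrating π-allyl complex over C12–C13–C14. The carbanion attacks the CH2 terminus C12 and forms C11–C12, which is a Tsuji–Trost allylic alkylation closest to the known palladium-catalysed medium-ring closures of sulfonyl-stabilised carbanions that prefer eight- over six-membered rings and to the known allylation of singly sulfonyl-stabilised carbanions at π-allylpalladium. Ring C closes in the endo sense (attack at the distal allyl terminus, olefin inside the eight-membered ring) at high dilution, helped by the rigid decalin whose trans-diequatorial C8–O and C9–C11 bonds hold the two arms gauche and close. The only new stereocentre is C11, expected mainly with the sulfonyl group turned away from the axial C17 and C20 methyls, and it is erased in step 11, while C14 becomes sp2. Regioselectivity for C12 over 6-exo attack at C14 is needed and rests on the unsubstituted terminus, the flanking C13 methyl, the inductive pull of the C15 oxygen and the bulk of the neopentyl-like carbanion. Z geometry is needed and follows because only the anti π-allyl isomer, reached by π–σ–π exchange and made more accessible by the C13 methyl, can span an eight-membered ring.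

Step 11
Reactants: 19 C11-(phenylsulfonyl) Z-oxocene
Product: 20 3β-TBSO-8α,15-epoxylabd-13(Z)-ene
Conditions: Mg turnings, MeOH–THF, 25 → 50 °C
Reagents that add atoms: none
Why: Reductive desulfonylation by single-electron transfer from magnesium in methanol cleaves the C11–S bond and protonates the carbanion, erasing the C11 stereocentre while the isolated olefin, the allylic ether and the silyl ether survive.

Step 12
Reactants: 20 3β-TBSO-8α,15-epoxylabd-13(Z)-ene
Product: 21 8α,15-epoxylabd-13(Z)-en-3β-ol
Conditions: n-Bu4NF, THF, 60 °C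
Reagents that add atoms: none
Why: Fluoride-driven desilylation under non-acidic conditions spares the acid-sensitive tertiary allylic ether.

Step 13
Reactants: 21 8α,15-epoxylabd-13(Z)-en-3β-ol
Product: 22 8α,15-epoxylabd-13(Z)-en-3-one
Conditions: n-Pr4N[RuO4] (5 mol %), N-methylmorpholine N-oxide, 4 Å MS, CH2Cl2, 25 °C
Reagents that add atoms: none
Why: Ley–Griffith oxidation converts the hindered secondary alcohol into the ketone under neutral conditions that leave the trisubstituted olefin alone.

Step 14
Reactants: 22 8α,15-epoxylabd-13(Z)-en-3-one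
Product: 23 C3 hydrazone of 22
Conditions: N2H4·H2O (excess), Et3N, EtOH, 85 °C, argon
Reagents that add atoms: hydrazine, NN
Why: Condensation of the neopentyl-type ketone with excess hydrazine gives the hydrazone; it is placed before epoxidation so that no epoxide meets hot hydrazine, and run under argon so that no diimide forms.

Step 15
Reactants: 23 C3 hydrazone of 22
Product: 24 3-bromo-8α,15-epoxylabda-2,13(Z)-diene
Conditions: NBS, 2-tert-butyl-1,1,3,3-tetramethylguanidine, CH2Cl2, 0 °C, slow addition of 23
Reagents that add atoms: N-bromosuccinimide, O=C1CCC(=O)N1Br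
Why: Barton vinyl halide synthesis: N-bromination and base-induced loss of HBr give the diazoalkane, whose bromination, loss of N2 and loss of the only available proton (C2–H) furnish the 3-bromo-2-ene, the hydrazone reacting far faster with NBS than the olefin does in a basic aprotic medium.

Step 16
Reactants: 24 3-bromo-8α,15-epoxylabda-2,13(Z)-diene
Product: 25 (13R,14S)-3-bromo-8α,15:13,14-diepoxylabd-2-ene
Conditions: 1,2:4,5-di-O-isopropylidene-β-L-erythro-2,3-hexodiulo-2,6-pyranose (30 mol %), KHSO5 (as 2KHSO5·KHSO4·K2SO4), K2CO3, n-Bu4NHSO4, MeCN–CH2(OMe)2–aq. Na2B4O7, 0 °C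
Reagents that add atoms: potassium peroxymonosulfate, [K+].[O-]S(=O)(=O)OO
Why: Shi epoxidation: the chiral dioxirane attacks only the electron-rich trisubstituted olefin (the bromoalkene is too electron-poor) through the spiro transition state established for 1-substituted cycloalkenes, and the L-series ketone delivers oxygen suprafacially to the face that sets 13R and 14S together, so the outcome rests on the reagent and not on an unknown conformational bias of ring C.

Step 17
Reactants: 25 (13R,14S)-3-bromo-8α,15:13,14-diepoxylabd-2-ene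
Product: 26 target (3S,13R,14S)-3β-bromo-8α,15:13,14-diepoxylabdane
Conditions: Mn(dpm)3 [tris(2,2,6,6-tetramethyl-3,5-heptanedionato)manganese] (10 mol %), PhSiH3, t-BuOOH, i-PrOH, 22 °C
Reagents that add atoms: none
Why: Metal-hydride hydrogen-atom-transfer hydrogenation, known to reduce bromoalkenes without loss of bromine: a hydrogen atom adds to C2 and the C3 α-bromo radical takes its hydrogen on the α face, away from the axial 4β and 10β methyls, which sets 3S with bromine equatorial (the thermodynamic epimer) while the epoxide is inert.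

Compound list

1 | (+)-sclareolide; trans-decalin γ-lactone, 5α-H, 9α-H, 8β-CH3, 10β-CH3, lactone O on C8α | CC1(C)CCC[C@]2(C)[C@H]3CC(=O)O[C@]3(C)CC[C@@H]12 | starting material
2 | 3β-hydroxysclareolide (3S, equatorial OH) | CC1(C)[C@@H](O)CC[C@]2(C)[C@H]3CC(=O)O[C@]3(C)CC[C@@H]12 | intermediate
3 | 3β-(tert-butyldimethylsilyloxy)sclareolide | CC1(C)[C@@H](O[Si](C)(C)C(C)(C)C)CC[C@]2(C)[C@H]3CC(=O)O[C@]3(C)CC[C@@H]12 | intermediate
4 | lactol of 3 (C12 hemiacetal, anomer mixture) | CC1(C)[C@@H](O[Si](C)(C)C(C)(C)C)CC[C@]2(C)[C@H]3CC(O)O[C@]3(C)CC[C@@H]12 | intermediate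
5 | 3β-TBSO-11-iododrimane-8α-yl formate (C9 β-CH2I, 8α-OCHO, 8β-CH3) | CC1(C)[C@@H](O[Si](C)(C)C(C)(C)C)CC[C@]2(C)[C@@H](CI)[C@](C)(OC=O)CC[C@@H]12 | intermediate
6 | thiophenol | Sc1ccccc1 | starting material
7 | 3β-TBSO-11-(phenylthio)drimane-8α-yl formate | CC1(C)[C@@H](O[Si](C)(C)C(C)(C)C)CC[C@]2(C)[C@@H](CSc3ccccc3)[C@](C)(OC=O)CC[C@@H]12 | intermediate (not isolated)
8 | 3β-TBSO-11-(phenylthio)drimane-8α-ol | CC1(C)[C@@H](O[Si](C)(C)C(C)(C)C)CC[C@]2(C)[C@@H](CSc3ccccc3)[C@](C)(O)CC[C@@H]12 | intermediate
9 | allyl bromide | C=CCBr | starting material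
10 | potassium 8α-alkoxide of 8 | CC1(C)[C@@H](O[Si](C)(C)C(C)(C)C)CC[C@]2(C)[C@@H](CSc3ccccc3)[C@](C)([O-])CC[C@@H]12.[K+] | intermediate (not isolated)
11 | 8α-allyloxy-3β-TBSO-11-(phenylthio)drimane | CC1(C)[C@@H](O[Si](C)(C)C(C)(C)C)CC[C@]2(C)[C@@H](CSc3ccccc3)[C@](C)(OCC=C)CC[C@@H]12 | intermediate
12 | 8α-allyloxy-3β-TBSO-11-(phenylsulfonyl)drimane | CC1(C)[C@@H](O[Si](C)(C)C(C)(C)C)CC[C@]2(C)[C@@H](CS(=O)(=O)c3ccccc3)[C@](C)(OCC=C)CC[C@@H]12 | intermediate
13 | secondary ozonide (1,2,4-trioxolane) of 12 | CC1(C)[C@@H](O[Si](C)(C)C(C)(C)C)CC[C@]2(C)[C@@H](CS(=O)(=O)c3ccccc3)[C@](C)(OCC3OCOO3)CC[C@@H]12 | intermediate (not isolated)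
14 | 2-[3β-TBSO-11-(phenylsulfonyl)drimane-8α-yloxy]acetaldehyde (C15H2–C14HO on O8) | CC1(C)[C@@H](O[Si](C)(C)C(C)(C)C)CC[C@]2(C)[C@@H](CS(=O)(=O)c3ccccc3)[C@](C)(OCC=O)CC[C@@H]12 | intermediate
15 | isopropenylmagnesium bromide | CC(=C)[Mg]Br | starting material
16 | bromomagnesium C14 alkoxide (C14 epimers) | CC1(C)[C@@H](O[Si](C)(C)C(C)(C)C)CC[C@]2(C)[C@@H](CS(=O)(=O)c3ccccc3)[C@](C)(OCC(O[Mg]Br)C(C)=C)CC[C@@H]12 | intermediate (not isolated)
17 | cyclisation precursor: C11 phenyl sulfone, 8α-OCH2CH(OBoc)C(CH3)=CH2, 3β-OTBS (C14 epimers) | CC1(C)[C@@H](O[Si](C)(C)C(C)(C)C)CC[C@]2(C)[C@@H](CS(=O)(=O)c3ccccc3)[C@](C)(OCC(OC(=O)OC(C)(C)C)C(C)=C)CC[C@@H]12 | intermediate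
18 | C11-lithio derivative of 17 | CC1(C)[C@@H](O[Si](C)(C)C(C)(C)C)CC[C@]2(C)[C@@H](C([Li])S(=O)(=O)c3ccccc3)[C@](C)(OCC(OC(=O)OC(C)(C)C)C(C)=C)CC[C@@H]12 | intermediate (not isolated)
19 | C11-(phenylsulfonyl) Z-oxocene, 3β-OTBS (C11 epimers) | CC1(C)[C@@H](O[Si](C)(C)C(C)(C)C)CC[C@]2(C)[C@H]3C(S(=O)(=O)c4ccccc4)C/C(C)=C\CO[C@]3(C)CC[C@@H]12 | intermediate
20 | 3β-TBSO-8α,15-epoxylabd-13(Z)-ene | CC1(C)[C@@H](O[Si](C)(C)C(C)(C)C)CC[C@]2(C)[C@H]3CC/C(C)=C\CO[C@]3(C)CC[C@@H]12 | intermediate
21 | 8α,15-epoxylabd-13(Z)-en-3β-ol | CC1(C)[C@@H](O)CC[C@]2(C)[C@H]3CC/C(C)=C\CO[C@]3(C)CC[C@@H]12 | intermediate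
22 | 8α,15-epoxylabd-13(Z)-en-3-one | CC1(C)C(=O)CC[C@]2(C)[C@H]3CC/C(C)=C\CO[C@]3(C)CC[C@@H]12 | intermediate
23 | C3 hydrazone of 22 | CC1(C)C(=NN)CC[C@]2(C)[C@H]3CC/C(C)=C\CO[C@]3(C)CC[C@@H]12 | intermediate
24 | 3-bromo-8α,15-epoxylabda-2,13(Z)-diene | CC1(C)C(Br)=CC[C@]2(C)[C@H]3CC/C(C)=C\CO[C@]3(C)CC[C@@H]12 | intermediate
25 | (13R,14S)-3-bromo-8α,15:13,14-diepoxylabd-2-ene | CC1(C)C(Br)=CC[C@]2(C)[C@H]3CC[C@@]4(C)O[C@H]4CO[C@]3(C)CC[C@@H]12 | intermediate
26 | CNP0311742.2, (3S,13R,14S)-3β-bromo-8α,15:13,14-diepoxylabdane | CC1(C)[C@@H](Br)CC[C@]2(C)[C@H]3CC[C@@]4(C)O[C@H]4CO[C@]3(C)CC[C@@H]12 | target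

Total step count: 17. Longest linear sequence: 17 steps (1 to 26).

Steps most likely to fail

Step 10. Several processes could divert the cyclisation:
- closure at the substituted terminus C14, giving a six-membered ring;
- loss of a C15 proton from the π-allyl complex, giving a diene;
- intermolecular coupling;
- sluggish capture of a carbanion that is only singly stabilised.

The fallback closes ring C at C13=C14 by metathesis instead. It sets out from 12. Deprotonation with n-BuLi in THF–DMPU at −78 °C and alkylation with 3-bromo-2-methylpropene should give the methallylated diene sulfone F1. Ring-closing metathesis of F1 with the second-generation Grubbs catalyst (H2IMes)(PCy3)Cl2Ru=CHPh in dilute refluxing CH2Cl2 should then join the allyl ether to the methallyl group. The ring size enforces the Z olefin, and the sequence returns to the route at 19.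

Step 16. Facial selectivity may be poor or reversed if the conformation of the oxocene shields the face that the catalyst addresses (a mismatched pairing). The fallback turns such an intrinsic bias to advantage and sets out from 24. NBS in aqueous 1,2-dimethoxyethane at 0 °C should form the bromonium ion on the more open face, and water should open it anti at the tertiary C13 to give the (13R,14R)-bromohydrin F2. K2CO3 in MeOH then closes the C13 alkoxide onto C14 with inversion. This places the epoxide on the face opposite to the first attack and returns to the route at 25.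

Step 15. Electrophilic bromine may attack the C13=C14 olefin, azine or geminal dibromide may form, or a C4 methyl may migrate in the α-bromo cation. The fallback avoids electrophilic bromine altogether and sets out from 22, bypassing 23. Enolisation towards C2 (the only enolisable side) with KN(SiMe3)2 and trapping with PhNTf2 should give the enol triflate F3. Nickel-catalysed triflate–bromide exchange (Ni(cod)2, LiBr, DMA–THF, 25 °C), a known reaction of enol triflates, then returns to the route at 24.

Further compounds

F1 | step 10 | 8α-allyloxy-3β-TBSO-11-(2-methylallyl)-11-(phenylsulfonyl)drimane (C11 epimers) | CC1(C)[C@@H](O[Si](C)(C)C(C)(C)C)CC[C@]2(C)[C@@H](C(CC(C)=C)S(=O)(=O)c3ccccc3)[C@](C)(OCC=C)CC[C@@H]12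
F2 | step 16 | (13R,14R)-3,14-dibromo-8α,15-epoxylabd-2-en-13-ol | CC1(C)C(Br)=CC[C@]2(C)[C@H]3CC[C@@](C)(O)[C@H](Br)CO[C@]3(C)CC[C@@H]12
F3 | step 15 | 8α,15-epoxylabda-2,13(Z)-dien-3-yl triflate | CC1(C)C(OS(=O)(=O)C(F)(F)F)=CC[C@]2(C)[C@H]3CC/C(C)=C\CO[C@]3(C)CC[C@@H]12
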